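## Structural features

The target joins two heterocycles through one methylene carbon. One is a 2,2-dimethyl-2H-chromene (benzene ring A fused to pyran ring B) and the other a 6-ethyl-4-hydroxy-5-methyl-2-pyranone (ring C), with the bridge running from chromene C6 to pyranone C3'. Ring A is hexasubstituted and of phloroglucinol origin: hydroxyls at C5 and C7, the bridge between them at C6, the (S)-2-methylbutanoyl ketone at C8, the pyran oxygen O1 on the neighbouring C8a, and C4a carrying the C3=C4 alkene. The only stereocentre is the chain carbon alpha to the aryl ketone. It has no stereogenic neighbour, so the stereochemical task is to bring it in from the chiral pool and never let it enolise, which argues against Lewis-acid acylium chemistry and hot base. Other fragile points are the styrene-like C3=C4 bond on a very electron-rich ring (acid, hydrogenation), the oxidisable polyphenol, and the methylene bridge, which forms and breaks under similar conditions. The real difficulty is regiochemical: the three oxygens of a symmetric phloroglucinol must be told apart so that ketone and ring oxygen end up on adjacent carbons (C8 and C8a), and the bridge must join two different nucleophiles and not two alike. The key step exploits the C8/C8a adjacency: an aryl C–C(=O) bond and an aryl C–O bond on neighbouring carbons are what the two ends of an aryne triple bond accept from a carboxylate, and the phenol so formed is the only free hydroxyl, marking where ring B must grow.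

## Logic of the disconnections

**24 ⇒ 16 + 21.** The bonds C6–CH2 and CH2–C3' are cut. Both ends are the most nucleophilic carbons of their rings, so a one-carbon electrophile can join them in the last step. This splits the molecule into two halves of similar size and keeps pyranone chemistry away from the chiral chromene. The forward step must place the carbon between two different partners. This is arranged by loading it onto 21 first (22, then 23) and by the fact that 16 has a single unsubstituted ring carbon. The medium must stay near neutral because of the alpha stereocentre.

**16 ⇒ 15 ⇒ 14 ⇒ 12 + 13.** First the two O–CH2OMe bonds are restored (16 to 15). Then ring B is opened across C4a–C4, which leads back to the aryl propargyl ether 14, and the O1–C2 bond is cut to give 12 and 13. The cut is made here because the three carbons and the gem-dimethyl group of ring B then come from the cheap 13, and the position of the ether oxygen alone decides the regiochemistry. Ring B and its sensitive alkene disappear from all earlier intermediates. The demand is that 12 carries exactly one free hydroxyl, ortho to the ketone, and one hydrogen-bearing ortho carbon, and that acetal removal spares the C3=C4 bond and the stereocentre.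

**12 ⇒ 9 + 10 (through 11).** The aryl C–C(=O) bond (future C8–acyl) and the aryl C–O bond on the adjacent carbon (future C8a–O1) are cut together. Two ortho bonds of this kind are the signature of an insertion across an aryne, and the acyl group then comes from a carboxylate and not from an acylium ion. The chiral chain is traced to the chiral-pool acid 10 and the aromatic part to an achiral silyl triflate. The forward step needs regioselective addition to the unsymmetrical 11, an acyl shift faster than protonation of the aryl anion, and no enolisation.

**9 ⇒ 7 ⇒ 3 ⇒ 2 ⇒ 1.** The O–S bond, the C2–Si bond, the carbamate O–C(=O) bond and two acetal O–CH2 bonds are cut in turn. Silicon must sit between the leaving-group oxygen and one acetal oxygen, which a carbamate-directed lithiation delivers, and the carbamate is afterwards removed without trace. The sequence ends at the symmetric 1. The demands are lithiation at C2 and not at C4, and acceptance of a statistical double protection of 1.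

**21 ⇒ 20 ⇒ 17 + 18.** The lactone bond O1'–C2' is cut, then the C5'–C6' bond (C4–C5 of the open chain). This reduces ring C to a beta-keto ester dianion and a propanoyl donor, two simple building blocks. The forward acylation must occur at the gamma carbon of the dianion and must stop at the ketone stage.

## Other disconnections considered

**Alternative 1:** Ring A itself is cut at C5–C6, C7–C8 and C4a–C5.
- Precursors: ring B arrives as the diazo ketone 2-diazo-1-(6,6-dimethyl-5,6-dihydro-4H-pyran-2-yl)ethan-1-one A2. C6, C7 and the bridge carbon come from the siloxyalkyne tert-butyldimethyl{[3-(triisopropylsilyloxy)prop-2-yn-1-yl]oxy}silane A3.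
- Forward key step: light would induce Wolff rearrangement of A2 to a vinylketene. A [2+2] addition to A3, four-electron opening of the cyclobutenone, six-electron closure and tautomerisation would give 6-[(tert-butyldimethylsilyloxy)methyl]-2,2-dimethyl-7-(triisopropylsilyloxy)chroman-5-ol A1.
- In favour: the polarity of the ynol ether dictates the regiochemistry, and all three ring oxygens emerge differentiated. The benzylic carbon on C6 is already present, so the pyranone could be attached through an ortho-quinone methide with no possibility of symmetrical dimers. On this last point the alternative is better than the chosen plan.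
- Against: A1 has hydrogen at C8 and a saturated ring B. The acyl group would still have to be introduced, either by acylium chemistry that endangers the stereocentre or by a halogenation and metalation detour. The chroman would need dehydrogenation, and A2 and A3 each take several steps.
- Comparison: mechanistically the pericyclic cascade is as well controlled as the aryne insertion, so the two are equal in regiochemical reliability. Structurally it builds a benzene ring that 1 supplies ready-made. In step count the chosen plan is clearly ahead, reaching ring A with the acyl group in place in five steps from 1.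

**Alternative 2:** The O1'–C6' bond of ring C is cut, so the pyranone is assembled last on a complete chromene.
- Precursor: tert-butyl 2-({5,7-bis(methoxymethoxy)-2,2-dimethyl-8-[(S)-2-methylbutanoyl]-2H-chromen-6-yl}methyl)-4-methyl-3-oxohepta-4,5-dienoate A5.
- Forward key step: with mild base the ester enolate oxygen would add to the central allene carbon (a 6-endo oxa-Michael addition). Proton transfer would give (S)-1-{6-[(2-tert-butoxy-6-ethyl-5-methyl-4-oxo-4H-pyran-3-yl)methyl]-5,7-bis(methoxymethoxy)-2,2-dimethyl-2H-chromen-8-yl}-2-methylbutan-1-one A4. Acid would then remove the tert-butyl group and both acetals together.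
- In favour: the bridge is made by C-alkylation between two defined partners, so homo-dimers cannot arise, which is better than the chosen plan. One acid step unmasks three oxygens, which is equal or better in protecting-group economy.
- Against: ring C is a two-step compound (21) when made separately. Building it on the chromene means enolate alkylation with a hindered, electron-rich benzylic electrophile and installation of a reactive allenyl ketone, all beside the epimerisable ketone. Competing C-cyclisation and allene isomerisation are possible. The C8/C8a problem is left untouched.
- Comparison: structurally it addresses the easy ring. Mechanistically the closure is plausible but less precedented than the lactonisation of step 10. In step economy it is linear where the chosen plan is convergent, and longer.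

**Alternative 3:** The aryl–oxygen bond C8a–O1 is cut.
- Precursor: (S)-1-{2-fluoro-3-[(Z)-3-hydroxy-3-methylbut-1-en-1-yl]-4,6-bis(methoxymethoxy)phenyl}-2-methylbutan-1-one A7.
- Forward key step: the tertiary alkoxide of A7 would add to the fluorine-bearing carbon, activated by the ortho ketone, and fluoride would leave from the Meisenheimer adduct. The product, (S)-1-[5,7-bis(methoxymethoxy)-2,2-dimethyl-2H-chromen-8-yl]-2-methylbutan-1-one A6, is the same compound as 15.
- In favour: the position of fluorine fixes the regiochemistry of ring B, which is equal to the chosen plan. The closure should run at or below room temperature and avoids both the alkylation of a chelated phenol and the 140 °C rearrangement, which is better in thermal mildness. The endgame would be identical.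
- Against: A7 has acyl, fluoro and (Z)-alkenyl groups on three contiguous carbons and is not within easy reach of 1. The acyl group must still be introduced separately. The (Z)-alkene needs an alkyne coupling and semi-hydrogenation. A strongly basic alkoxide is generated in the same molecule as the epimerisable alpha carbon.
- Comparison: structurally the key step forms one bond (C8a–O1) where the chosen step forms two (C8–acyl and C8a–O). Mechanistically both are reliable. In step economy several extra steps would be needed to arrive at the same intermediate.

Key step: step 5

Remark on the chemistry: chromene positions are numbered O1, C2 to C8a and pyranone positions are primed. Commercial (S)-2-methylbutanoic acid is assumed to be of high enantiomeric purity.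

Remark on the chemistry: ring C is built from methyl 3-oxopentanoate. Its 2-methyl homologue would need a Claisen condensation at an ester flanked by an acidic C–H or, used as its dianion, would put a methyl group on C3', where the bridge must go.

Remark on the chemistry: the aryne precursor 9 and the insertion product 12 were checked atom by atom. Silicon between the triflate and one acetal oxygen leads to oxygen at C1 and acyl at C2, which is the pattern of 12, and the chain is (S) throughout. No structural correction is needed.

## Route

Step 1
Reactants: 1 phloroglucinol (benzene-1,3,5-triol, anhydrous)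
Product: 2 3,5-bis(methoxymethoxy)phenol
Conditions: MOMCl (2.0 equiv), i-Pr2NEt, DMF, 0 °C → rt
Reagents that add atoms: chloromethyl methyl ether, COCCl
Why: Williamson-type O-alkylation of two of the three equivalent phenols; the reaction is statistical, so the bis-ether should be the main fraction at two equivalents and is separated from the mono-ether (which can be re-alkylated) and the tris-ether.

Step 2
Reactants: 2 3,5-bis(methoxymethoxy)phenol
Product: 3 3,5-bis(methoxymethoxy)phenyl N-isopropylcarbamate
Conditions: i-PrNCO, Et3N (cat.), CH2Cl2, rt
Reagents that add atoms: isopropyl isocyanate, CC(C)N=C=O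
Why: Base-catalysed addition of the phenol to the isocyanate; the N-isopropylcarbamate is chosen because it directs ortho-metalation strongly and can later be removed with mild amine base.

Step 3
Reactants: 3 3,5-bis(methoxymethoxy)phenyl N-isopropylcarbamate
Product: 7 3,5-bis(methoxymethoxy)-2-(trimethylsilyl)phenyl N-isopropylcarbamate, via N-silyl carbamate 4 (not isolated), via aryllithium 5 (not isolated), via N-silyl arylsilane 6 (not isolated)
Conditions: TMSOTf, TMEDA, Et2O, 0 °C → rt; n-BuLi, TMEDA, −78 °C; TMSCl, −78 °C → rt; aq. NH4Cl
Reagents that add atoms: chlorotrimethylsilane, C[Si](C)(C)Cl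
Why: Directed ortho-metalation: transient N-silylation masks the N–H, the carbamate and the adjacent acetal oxygen together direct lithium to C2, and the silyl chloride traps the anion; the nitrogen-bound silyl group is lost on aqueous work-up.

Step 4
Reactants: 7 3,5-bis(methoxymethoxy)-2-(trimethylsilyl)phenyl N-isopropylcarbamate
Product: 9 3,5-bis(methoxymethoxy)-2-(trimethylsilyl)phenyl trifluoromethanesulfonate, via silylphenol 8 (not isolated)
Conditions: DBU, Et2NH, MeCN, 40 °C; then PhNTf2, rt
Reagents that add atoms: N-phenylbis(trifluoromethanesulfonimide), O=S(=O)(N(c1ccccc1)S(=O)(=O)C(F)(F)F)C(F)(F)F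
Why: Base-induced E1cB loss of isopropyl isocyanate from the N–H carbamate, with diethylamine as scavenger, frees the phenoxide, which the mild triflyl donor sulfonylates in the same flask; no acid touches the acetals or the aryl–silicon bond.

Step 5
Reactants: 9 3,5-bis(methoxymethoxy)-2-(trimethylsilyl)phenyl trifluoromethanesulfonate; 10 (S)-2-methylbutanoic acid
Product: 12 (S)-1-[2-hydroxy-4,6-bis(methoxymethoxy)phenyl]-2-methylbutan-1-one, via aryne 11 (not isolated)
Conditions: CsF (4 equiv), THF, 125 °C (sealed tube)
Reagents that add atoms: none
Why: Fluoride attacks silicon in 9 and triflate leaves, giving aryne 11 (C1 and C2 the aryne carbons, C3 bearing the flanking acetal oxygen); the cesium carboxylate of 10 adds through oxygen to C1, because the oxygen on C3 polarises and distorts the triple bond and stabilises negative charge on C2. The aryl anion at C2 then attacks the adjacent ester carbonyl through a strained four-membered alkoxide, which collapses by C–O cleavage to the ortho-acyl phenoxide, protonated to 12 on work-up. The closest known reaction type is the insertion of arynes into the carbon–oxygen sigma bond of carboxylic acids to give ortho-hydroxyaryl ketones, a relative of the anionic Fries shift. No ring is closed and no stereocentre is created; the existing one is carried through because the carbonyl carbon is attacked only by a carbanion and never becomes an acylium ion or a ketene. Regioselectivity is the selectivity that matters most, and the acetal oxygen on C3 secures it by sending oxygen to C1 and the acyl group to C2. The acyl shift must also outrun protonation of the aryl anion, which would give the simple aryl ester; high temperature, an aprotic medium and excess CsF favour the shift. The product is formed as a phenoxide whose carbonyl is strongly deactivated and flanked by two ortho substituents, which should make enolisation slow.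

Step 6
Reactants: 12 (S)-1-[2-hydroxy-4,6-bis(methoxymethoxy)phenyl]-2-methylbutan-1-one; 13 3-chloro-3-methylbut-1-yne
Product: 14 (S)-1-[2,4-bis(methoxymethoxy)-6-(2-methylbut-3-yn-2-yloxy)phenyl]-2-methylbutan-1-one
Conditions: CuCl2·2H2O (cat.), DBU, MeCN, 0 °C
Reagents that add atoms: none
Why: Copper-catalysed propargylic etherification of a phenol with a tertiary propargylic chloride, through a copper acetylide that ionises to an allenylidene-type electrophile; the ortho-acyl phenol is acidic enough to be deprotonated by the amidine at 0 °C, where the alpha carbon of the ketone is not at risk.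

Step 7
Reactants: 14 (S)-1-[2,4-bis(methoxymethoxy)-6-(2-methylbut-3-yn-2-yloxy)phenyl]-2-methylbutan-1-one
Product: 15 (S)-1-[5,7-bis(methoxymethoxy)-2,2-dimethyl-2H-chromen-8-yl]-2-methylbutan-1-one
Conditions: o-xylene (degassed), 140 °C
Reagents that add atoms: none
Why: Aromatic propargyl Claisen rearrangement to the only hydrogen-bearing ortho carbon, then enolisation, 1,5-hydrogen shift and oxa-6π electrocyclisation give the 2,2-dimethylchromene; the other ortho position is blocked by the ketone, so the ring oxygen stays next to the acyl group, and the neutral medium leaves the stereocentre alone.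

Step 8
Reactants: 15 (S)-1-[5,7-bis(methoxymethoxy)-2,2-dimethyl-2H-chromen-8-yl]-2-methylbutan-1-one
Product: 16 (S)-1-(5,7-dihydroxy-2,2-dimethyl-2H-chromen-8-yl)-2-methylbutan-1-one
Conditions: HCl (conc., cat.), MeOH, rt → 40 °C
Reagents that add atoms: none
Why: Acid-catalysed acetal exchange transfers both methoxymethyl groups to methanol; the ketone, conjugated with and hydrogen-bonded to the new phenols, should enolise only slowly in dilute acid at this temperature, and the electron-withdrawing acyl group tempers protonation of the C3=C4 bond.

Step 9
Reactants: 17 methyl 3-oxopentanoate; 18 N-methoxy-N-methylpropanamide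
Product: 20 methyl 4-methyl-3,5-dioxoheptanoate, via dilithium dienolate 19 (not isolated)
Conditions: LiN(i-Pr)2 (2.2 equiv), THF, −78 → 0 °C; then 18, −78 °C → rt; aq. HCl
Reagents that add atoms: none
Why: C-acylation of a beta-keto ester dianion at its more reactive gamma carbon; the N-methoxy-N-methyl amide stops at the chelated tetrahedral adduct, so the acidic tricarbonyl product is released only on work-up and consumes no further dianion.

Step 10
Reactants: 20 methyl 4-methyl-3,5-dioxoheptanoate
Product: 21 6-ethyl-4-hydroxy-5-methyl-2H-pyran-2-one
Conditions: DBU, toluene, 110 °C; then aq. HCl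
Reagents that add atoms: none
Why: Base-mediated lactonisation of a 3,5-dioxo ester: the C5 enol oxygen attacks the methyl ester and methanol is lost, giving the 4-hydroxy-2-pyranone as its stable conjugated tautomer.

Step 11
Reactants: 21 6-ethyl-4-hydroxy-5-methyl-2H-pyran-2-one; 16 (S)-1-(5,7-dihydroxy-2,2-dimethyl-2H-chromen-8-yl)-2-methylbutan-1-one
Product: 24 6-ethyl-3-({5,7-dihydroxy-2,2-dimethyl-8-[(S)-2-methylbutanoyl]-2H-chromen-6-yl}methyl)-4-hydroxy-5-methyl-2H-pyran-2-one (the target), via Mannich base 22 (not isolated), via methylidene pyrandione 23 (not isolated)
Conditions: CH2=NMe2+ I− (1.0 equiv), MeCN, rt; then 16, 60 °C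
Reagents that add atoms: N,N-dimethylmethylideneammonium iodide (Eschenmoser's salt), C=[N+](C)C.[I-]
Why: Mannich aminomethylation of the pyranone at C3', thermal loss of dimethylamine to the 3-methylidene-2,4-dione, and Friedel–Crafts-type conjugate addition of C6 of 16, its only unsubstituted ring carbon; loading the one-carbon unit on the pyranone before 16 is added keeps symmetrical dimers down, and the medium stays near neutral.

## Compound list

1 | phloroglucinol (benzene-1,3,5-triol) | Oc1cc(O)cc(O)c1 | starting material
2 | 3,5-bis(methoxymethoxy)phenol | COCOc1cc(O)cc(OCOC)c1 | intermediate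
3 | 3,5-bis(methoxymethoxy)phenyl N-isopropylcarbamate | COCOc1cc(OCOC)cc(OC(=O)NC(C)C)c1 | intermediate
4 | 3,5-bis(methoxymethoxy)phenyl N-isopropyl-N-(trimethylsilyl)carbamate | COCOc1cc(OCOC)cc(OC(=O)N(C(C)C)[Si](C)(C)C)c1 | intermediate
5 | 2-lithio-3,5-bis(methoxymethoxy)phenyl N-isopropyl-N-(trimethylsilyl)carbamate | COCOc1cc(OCOC)c([Li])c(OC(=O)N(C(C)C)[Si](C)(C)C)c1 | intermediate
6 | 3,5-bis(methoxymethoxy)-2-(trimethylsilyl)phenyl N-isopropyl-N-(trimethylsilyl)carbamate | COCOc1cc(OCOC)c([Si](C)(C)C)c(OC(=O)N(C(C)C)[Si](C)(C)C)c1 | intermediate
7 | 3,5-bis(methoxymethoxy)-2-(trimethylsilyl)phenyl N-isopropylcarbamate | COCOc1cc(OCOC)c([Si](C)(C)C)c(OC(=O)NC(C)C)c1 | intermediate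
8 | 3,5-bis(methoxymethoxy)-2-(trimethylsilyl)phenol | COCOc1cc(O)c([Si](C)(C)C)c(OCOC)c1 | intermediate
9 | 3,5-bis(methoxymethoxy)-2-(trimethylsilyl)phenyl trifluoromethanesulfonate | COCOc1cc(OCOC)c([Si](C)(C)C)c(OS(=O)(=O)C(F)(F)F)c1 | intermediate
10 | (S)-2-methylbutanoic acid | CC[C@H](C)C(=O)O | starting material
11 | 3,5-bis(methoxymethoxy)benzyne (1,2-didehydro-3,5-bis(methoxymethoxy)benzene) | COCOC1=CC(OCOC)=CC#C1 | intermediate
12 | (S)-1-[2-hydroxy-4,6-bis(methoxymethoxy)phenyl]-2-methylbutan-1-one | CC[C@H](C)C(=O)c1c(O)cc(OCOC)cc1OCOC | intermediate
13 | 3-chloro-3-methylbut-1-yne | CC(C)(Cl)C#C | starting material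
14 | (S)-1-[2,4-bis(methoxymethoxy)-6-(2-methylbut-3-yn-2-yloxy)phenyl]-2-methylbutan-1-one | CC[C@H](C)C(=O)c1c(OC(C)(C)C#C)cc(OCOC)cc1OCOC | intermediate
15 | (S)-1-[5,7-bis(methoxymethoxy)-2,2-dimethyl-2H-chromen-8-yl]-2-methylbutan-1-one | CC[C@H](C)C(=O)c1c(OCOC)cc(OCOC)c2C=CC(C)(C)Oc12 | intermediate
16 | (S)-1-(5,7-dihydroxy-2,2-dimethyl-2H-chromen-8-yl)-2-methylbutan-1-one | CC[C@H](C)C(=O)c1c(O)cc(O)c2C=CC(C)(C)Oc12 | intermediate
17 | methyl 3-oxopentanoate | CCC(=O)CC(=O)OC | starting material
18 | N-methoxy-N-methylpropanamide | CCC(=O)N(C)OC | starting material
19 | dilithium dienolate of methyl 3-oxopentanoate | [Li+].[Li+].CC=C([O-])C=C([O-])OC | intermediate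
20 | methyl 4-methyl-3,5-dioxoheptanoate (C4 configuration irrelevant, enolised) | CCC(=O)C(C)C(=O)CC(=O)OC | intermediate
21 | 6-ethyl-4-hydroxy-5-methyl-2H-pyran-2-one | CCc1oc(=O)cc(O)c1C | intermediate
22 | 3-[(dimethylamino)methyl]-6-ethyl-4-hydroxy-5-methyl-2H-pyran-2-one | CCc1oc(=O)c(CN(C)C)c(O)c1C | intermediate
23 | 6-ethyl-5-methyl-3-methylidene-2H-pyran-2,4(3H)-dione | CCC1=C(C)C(=O)C(=C)C(=O)O1 | intermediate
24 | 6-ethyl-3-({5,7-dihydroxy-2,2-dimethyl-8-[(S)-2-methylbutanoyl]-2H-chromen-6-yl}methyl)-4-hydroxy-5-methyl-2H-pyran-2-one | CCc1oc(=O)c(Cc2c(O)c3c(c(C(=O)[C@@H](C)CC)c2O)OC(C)(C)C=C3)c(O)c1C | target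

## Step count and least certain steps

Total step count: 11. Longest linear sequence: 9 steps (steps 1 to 8, then step 11); the pyranone branch is steps 9 and 10.

**Step 5 (key step).**
- Risk: slow enolisation of the alpha carbon in hot, basic fluoride would erode the configuration.
- Risk: protonation of the aryl anion before the acyl shift would stop the sequence at the aryl ester.
- Risk: incomplete regiocontrol in the addition to 11 would place the acyl group on the wrong carbon.
- Fallback: 3 is silylated to 4 and lithiated to 5 exactly as in step 3. The anion 5 is quenched with (S)-N-methoxy-N,2-dimethylbutanamide F1, made from 10 by standard amide coupling with N,O-dimethylhydroxylamine. Work-up, which also removes the nitrogen-bound silyl group, would give (S)-3,5-bis(methoxymethoxy)-2-(2-methylbutanoyl)phenyl N-isopropylcarbamate F2. Amine-induced loss of isopropyl isocyanate (Et2NH, DBU, MeCN, rt) then returns to the route at 12. This path forms the ketone at −78 °C from a chelated tetrahedral adduct, so no acylium ion and no hot fluoride are involved.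

**Step 3.**
- Risk: the silyl triflate may activate and cleave one acetal.
- Risk: lithiation may compete at C4 between the two acetal oxygens, because the N-silylated carbamate is bulky.
- Fallback: 2 is carbamoylated with N,N-diethylcarbamoyl chloride to 3,5-bis(methoxymethoxy)phenyl N,N-diethylcarbamate F3, which needs no transient protection. Treatment with s-BuLi/TMEDA at −78 °C and TMSCl would give 3,5-bis(methoxymethoxy)-2-(trimethylsilyl)phenyl N,N-diethylcarbamate F4. LiAlH4 in THF reduces the carbamate off, which returns to the route at silylphenol 8, and 8 is triflated to 9 as in the second stage of step 4.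

**Step 6.**
- Risk: O-alkylation may be slow because the phenol is hydrogen-bonded to the ketone and hindered, and loss of HCl from 13 would then consume the chloride.
- Fallback: 12 is taken directly to 15 by condensation with 3-methylbut-2-enal under ethylenediammonium diacetate catalysis in toluene at 100 °C. C-alkylation at the only free carbon ortho to the hydroxyl, dehydration to an ortho-quinone methide and oxa-6π closure would follow. This path bypasses 14.

**Step 8.**
- Risk: acid may add methanol across the electron-rich C3=C4 bond or start oligomerisation there, and prolonged exposure may slowly epimerise the alpha carbon.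
- Fallback: the acetals are removed one stage earlier, from 14, with dilute methanolic HCl at room temperature, before the styrene-type double bond exists. This would give (S)-1-[2,4-dihydroxy-6-(2-methylbut-3-yn-2-yloxy)phenyl]-2-methylbutan-1-one F5, whose tertiary propargylic ether ionises far less readily than an acetal. Heating F5 in o-xylene at 140 °C would then close ring B and return to the route at 16.

**Step 11.**
- Risk: scrambling of the one-carbon unit (retro-Mannich exchange) would lead to self-coupling of either partner.
- Risk: the methylidene dione 23 may undergo cycloaddition at the C3=C4 bond of 16.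
- Fallback: the roles are reversed. 16 is aminomethylated at C6 with the same iminium salt to (S)-1-{6-[(dimethylamino)methyl]-5,7-dihydroxy-2,2-dimethyl-2H-chromen-8-yl}-2-methylbutan-1-one F6. Warming F6 with 21 generates the ortho-quinone methide on the chromene, which is trapped by C3' of the pyranone, and the route is rejoined at 24.

## Further compounds

F1 | step 5 | (S)-N-methoxy-N,2-dimethylbutanamide | CC[C@H](C)C(=O)N(C)OC
F2 | step 5 | (S)-3,5-bis(methoxymethoxy)-2-(2-methylbutanoyl)phenyl N-isopropylcarbamate | CC[C@H](C)C(=O)c1c(OC(=O)NC(C)C)cc(OCOC)cc1OCOC
F3 | step 3 | 3,5-bis(methoxymethoxy)phenyl N,N-diethylcarbamate | CCN(CC)C(=O)Oc1cc(OCOC)cc(OCOC)c1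
F4 | step 3 | 3,5-bis(methoxymethoxy)-2-(trimethylsilyl)phenyl N,N-diethylcarbamate | CCN(CC)C(=O)Oc1cc(OCOC)cc(OCOC)c1[Si](C)(C)C
F0 | step 6 | none | none
F5 | step 8 | (S)-1-[2,4-dihydroxy-6-(2-methylbut-3-yn-2-yloxy)phenyl]-2-methylbutan-1-one | CC[C@H](C)C(=O)c1c(OC(C)(C)C#C)cc(O)cc1O
F6 | step 11 | (S)-1-{6-[(dimethylamino)methyl]-5,7-dihydroxy-2,2-dimethyl-2H-chromen-8-yl}-2-methylbutan-1-one | CC[C@H](C)C(=O)c1c(O)c(CN(C)C)c(O)c2C=CC(C)(C)Oc12
A1 | alternative 1 | 6-[(tert-butyldimethylsilyloxy)methyl]-2,2-dimethyl-7-(triisopropylsilyloxy)chroman-5-ol | CC1(C)CCc2c(O1)cc(O[Si](C(C)C)(C(C)C)C(C)C)c(CO[Si](C)(C)C(C)(C)C)c2O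
A2 | alternative 1 | 2-diazo-1-(6,6-dimethyl-5,6-dihydro-4H-pyran-2-yl)ethan-1-one | CC1(C)CCC=C(O1)C(=O)C=[N+]=[N-]
A3 | alternative 1 | tert-butyldimethyl{[3-(triisopropylsilyloxy)prop-2-yn-1-yl]oxy}silane | CC(C)[Si](OC#CCO[Si](C)(C)C(C)(C)C)(C(C)C)C(C)C
A4 | alternative 2 | (S)-1-{6-[(2-tert-butoxy-6-ethyl-5-methyl-4-oxo-4H-pyran-3-yl)methyl]-5,7-bis(methoxymethoxy)-2,2-dimethyl-2H-chromen-8-yl}-2-methylbutan-1-one | CC[C@H](C)C(=O)c1c(OCOC)c(Cc3c(OC(C)(C)C)oc(CC)c(C)c3=O)c(OCOC)c2C=CC(C)(C)Oc12
A5 | alternative 2 | tert-butyl 2-({5,7-bis(methoxymethoxy)-2,2-dimethyl-8-[(S)-2-methylbutanoyl]-2H-chromen-6-yl}methyl)-4-methyl-3-oxohepta-4,5-dienoate (C2 and allene axis unspecified) | CC[C@H](C)C(=O)c1c(OCOC)c(CC(C(=O)OC(C)(C)C)C(=O)C(C)=C=CC)c(OCOC)c2C=CC(C)(C)Oc12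
A6 | alternative 3 | (S)-1-[5,7-bis(methoxymethoxy)-2,2-dimethyl-2H-chromen-8-yl]-2-methylbutan-1-one | CC[C@H](C)C(=O)c1c(OCOC)cc(OCOC)c2C=CC(C)(C)Oc12
A7 | alternative 3 | (S)-1-{2-fluoro-3-[(Z)-3-hydroxy-3-methylbut-1-en-1-yl]-4,6-bis(methoxymethoxy)phenyl}-2-methylbutan-1-one | CC[C@H](C)C(=O)c1c(F)c(/C=C\C(C)(C)O)c(OCOC)cc1OCOC
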